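(The numbers in the tables come from a simulation on assumed constants; the scatter is artificial.)

You cannot read this flask off any run, because neither earlier run was made at its loading.

| setting | north-west | south | flask |
|---|---|---|---|
| starting material | 0.10 M | 0.10 M | 0.10 M |
| second substrate | 1 equiv | 1 equiv | 1.00 equiv |
| coupling partner | 1 equiv (fed, over 1.5 h) | 1 equiv (fed, over 1.5 h) | 1.00 equiv (fed, over 1.5 h) |
| protic impurity | 0.050 M | 0.050 M | 0.0500 M |
| precatalyst | 0.05 mol% | 0.2 mol% | 0.099 mol% |
| remark | run made earlier | run made earlier |  |
| time |  |  | 4.0 h |

| run | time / h | target / % |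
|---|---|---|
| north-west | 0.200 | 0.8 |
| north-west | 0.333 | 0 |
| north-west | 0.667 | 0.6 |
| north-west | 1.33 | 2.5 |
| north-west | 2.50 | 10.2 |
| south | 0.200 | 0.4 |
| south | 0.333 | 0 |
| south | 0.667 | 1.4 |
| south | 1.33 | 8.9 |
| south | 2.50 | 33.4 |

(scatter of a reading: 0.5 percentage points)



- amount of target in percent of the starting material charged, at 25 min, 80 min, 2.5 h and 4.0 h

Go to logarithms and ask which given numbers matter. Starting material, second substrate, coupling partner, feed time and protic impurity stand in the flask as in both runs, so they need no correction. The loading differs, so lay it on a logarithmic axis, like frequency on a Bode plot: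

ln(0.099 mol% / 0.05 mol%) / ln(0.2 mol% / 0.05 mol%) = 0.493

Call this the log position, the fraction of the way from the north-west run to the south run at which the flask sits. It is about half, so take the geometric mean of the two readings at equal time, weighted by that position.

Now test the inputs. The slope between the runs at 2.5 h is 0.856, so a slip of one percent in the loading moves the target by that many percent. At 2.5 h the north-west reading passes on 2.49% of error, more than the south reading's 0.738%. At 80 min the north-west reading passes on 10.1%. The readings at 0.333 h, 0% and 0%, are lost in a scatter of 0.5 percentage points, so take no weight from them.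

Then reckon:

80 min: 2.5% and 8.9% give 4.67%

2.5 h: 10.2% and 33.4% give 18.3%

Carry the power of time between these two back to 25 min: 0.374%. Hold their straight line on to 4.0 h: 35.8%, an extrapolation with no reading behind it.

The forecast, taking “about twice the north-west values” up to 2.5 h, gives 0.2%, 4.7% and 18.5%, then runs on from there at a fading rate to an extrapolated 34% at 4.0 h, below mine at both ends.

The flask gives 0.175% at 25 min, 4.73% at 80 min, 19.2% at 2.5 h and 38.3% at 4.0 h.

    starting material + free catalyst ⇌ catalyst intermediate A (K = 19.0 M⁻¹, k = 40000 M⁻¹ h⁻¹)
    precatalyst → free catalyst (k = 0.350 h⁻¹)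
    coupling partner + catalyst intermediate B → free catalyst + second product (k = 2000 M⁻¹ h⁻¹)
    second substrate + protic impurity → quenched substrate (k = 4.60 M⁻¹ h⁻¹)
    coupling partner + catalyst intermediate A → free catalyst + target (k = 5900 M⁻¹ h⁻¹)
    second substrate + free catalyst ⇌ catalyst intermediate B (K = 4.20 M⁻¹, k = 72000 M⁻¹ h⁻¹)

At 1.50 h this flask still holds 59.2% of its catalyst as precatalyst. Set the flask's own targets back between the two runs on the logarithmic axis: they sit at 0.502 of the way at 80 min and 0.533 at 2.5 h, against a log position of 0.493.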